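(The runs were computed from invented constants, noise included.)

| flask | starting material | reagent | remark | time |
|---|---|---|---|---|
| larch | 0.013 M | 1.05 equiv (fed, over 2.5 min) | run made earlier; the fed solution adds 0.50 times the starting volume |  |
| oak | 0.030 M | 1.05 equiv (fed, over 2.5 min) | run made earlier; the fed solution adds 0.50 times the starting volume |  |
| ash | 0.020 M | 2.1 equiv (fed, over 2.5 min) | run made earlier; the fed solution adds 0.50 times the starting volume |  |
| flask | 0.020 M | 1.05 equiv (fed, over 2.5 min) | the fed solution adds 0.50 times the starting volume | 25 h |

| run | time / h | product / % | starting material / % |
|---|---|---|---|
| larch | 4.00 | 73 | 1 |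
| larch | 8.00 | 75 | 3 |
| larch | 12.0 | 70 | 0 |
| larch | 15.0 | 73 | 0 |
| larch | 20.0 | 75 | 1 |
| larch | 25.0 | 78 | 0 |
| oak | 2.00 | 68 | 1 |
| oak | 3.00 | 73 | 0 |
| oak | 6.00 | 85 | 0 |
| oak | 10.0 | 83 | 0 |
| oak | 15.0 | 89 | 0 |
| oak | 25.0 | 81 | 1 |
| ash | 5.00 | 88 | 0 |
| ash | 10.0 | 92 | 1 |
| ash | 15.0 | 90 | 0 |
| ash | 20.0 | 92 | 0 |
| ash | 25.0 | 91 | 2 |

(scatter of a reading: 2 percentage points)

1. at 25 h, what has stopped the reaction, if anything has (the reagent has run out first / forward and back rates have come level / all of the starting material has reacted / it is still moving)
2. amount of product at 25 h, in percent of the starting material charged

- charges are per starting volume, the dose included; the dosed solution carries all of it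
- the earlier runs were read with a standard deviation of 2 percentage points
- the reaction counts as stopped when no species that holds the starting material changes by six tenths of a point or more over the second half of the time

At 25 h, the time you read the flask, the earlier runs point to a plateau: the oak run shows 1 % starting material as early as 2.00 h, and its product climbs from 68 % then to 85 % at 6.00 h, after which it wanders around a level. So the task is to estimate that level.

This estimate is mine. Suppose starting material goes two ways: with the reagent, at a rate that carries both concentrations, and on its own, at a rate that carries its own concentration. Divide one rate by the other and the starting material cancels, which leaves an easy integral: the amount lost equals a constant times ln(reagent charged / reagent left). Reagent used counts as product.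

The larch plateau of 74.0 % gives 0.00277 M for that constant. The oak plateau of 84.5 %, from 6.00 h on, gives 0.00285 M. Their mean, 0.00281 M, is a reading of the side constant: the concentration of reagent present at a given moment, not the amount charged, at which both ways run equally fast, a selectivity factor with a unit. Both are counted on the charges as printed, since every run has the same feed volume.

For the flask, the share lost is the side constant over the starting concentration, times ln(equivalents charged / equivalents left). The equivalents left depend on the answer, so start from a guess, the midpoint 79.3 %. That gives 80.3 %. The guess is the weak link, so put this result back in its place, which returns 79.7 % product and leaves 24.1 % of the reagent.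

The forecast says all of the starting material has reacted and 80 %, on the grounds that “The shortfall grows on dilution and shrinks with excess reagent”.

The simulation gives all of the starting material has reacted and 79.6 %.

    starting material + reagent → intermediate A (k = 18.3 /M/min)
    starting material → intermediate B (k = 0.0295 /min)
    intermediate A → intermediate C (k = 0.136 /min)
    intermediate B ⇌ intermediate D (K = 0.531, k = 0.0605 /min)
    intermediate C → product (k = 0.0155 /min)
    intermediate D ⇌ intermediate E (K = 0.898, k = 0.0878 /min)

The flask holds 0 % starting material and 24 % of its reagent at 25.0 h. Now cut the reagent to 0.420 equiv in the neighbouring flask, the other charges and the time held. The same constant, with the reagent nearly used up, puts the reagent left at exp(−lost / side constant), which is 1.61 %, and so the product at 41.3 %. That neighbouring flask ends with 1.0 % of its reagent and 41.6 % product.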